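**Retrosynthetic overview**

1. Target (A/B-cis labdane, labdane numbering) ⇐ O-acetylation, desilylation and ester O-demethylation ⇐ C8 ketone methylenation ⇐ conjugate reduction of a Δ6-8-oxo cis-decalin that already carries the side chain.
2. C9–C11 bond ⇐ α′-alkylation of the ring B enone with a triflate made from (R)-linalool, which supplies C13.
3. Ring B ⇐ Lewis acid formal [4+2] union of a ring A cyclohexene (C5=C10, C4 already quaternary) with 3-(benzyloxy)cyclobutanone: C5 and C10 insert into the four-membered ring C6–C7–C8–C9, a two-atom ring expansion that gives the cis-fused decalin.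
4. Enabling feature: the strained C6–C9 bond of the cyclobutanone, flanked by the benzyloxy donor on C6 and the C8 carbonyl, which a Lewis acid opens to an oxocarbenium (C6)/enolate (C9) zwitterion.
5. Order of ring formation: ring A first (from a cyclohexanone, C4 set by auxiliary-controlled methylation), ring B second by the ring expansion; C5 and C10 are set in that step, C9 in the alkylation.

Key step: step 6

Remark: the SMILES places H5 cis to the C10 methyl and to the C4 carboxyl, so the target is the A/B-cis labdane (4S,5S,9S,10R,13R) and the route is built for a cis-decalin. Atoms are numbered as in labdanes (ring A = C1–C5 and C10; ring B = C5–C10; C17 = exocyclic CH2; C18 = methyl and C19 = carboxyl on C4; C20 = methyl on C10; side chain C11–C16). Compound 2 is used as the free base.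

**Route**

Step 1
Reactants: 1 methyl 2-oxocyclohexane-1-carboxylate; 2 tert-butyl D-valinate
Product: 3 methyl 2-{[(2R)-1-tert-butoxy-3-methyl-1-oxobutan-2-yl]amino}cyclohex-1-ene-1-carboxylate
Conditions: BF3·OEt2 (cat.), benzene, reflux, azeotropic removal of water
Reagents that add atoms: none
Why: Acid-catalysed condensation of the β-keto ester with the primary amine (enamine formation) gives the hydrogen-bonded enamino ester that carries the valine auxiliary, and no stereocentre is formed.

Step 2
Reactants: 3 methyl 2-{[(2R)-1-tert-butoxy-3-methyl-1-oxobutan-2-yl]amino}cyclohex-1-ene-1-carboxylate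
Product: 5 methyl (1S)-1-methyl-2-oxocyclohexane-1-carboxylate, via methylated ketimine 4 (not isolated)
Conditions: LiN(iPr)2, toluene, −78 °C; HMPA (1 equiv); MeI, −55 °C; then 1 M aq. HCl, rt
Reagents that add atoms: iodomethane, CI; water, O
Why: This is the auxiliary-controlled alkylation of a chelated lithio-enamine of an α-substituted β-keto ester (chiral enamine alkylation): the valine unit on the lithium chelate differentiates the two faces so that MeI creates the quaternary centre (C4 of the target) as S, the donor additive being the one that delivers this sense (tert-butyl L-valinate is the mirror-image option), and acid hydrolysis of imine 4 releases ketone 5.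

Step 3
Reactants: 5 methyl (1S)-1-methyl-2-oxocyclohexane-1-carboxylate
Product: 6 methyl (1S)-1,3-dimethyl-2-oxocyclohexane-1-carboxylate (both C3 epimers)
Conditions: LiN(iPr)2, THF, −78 °C; MeI, −78 to 0 °C
Reagents that add atoms: iodomethane, CI
Why: Kinetic enolate alkylation at the only enolisable α-carbon (future C10) installs the future C20 methyl, the new centre forming as an epimer mixture that is of no consequence because it becomes sp2 in step 4.

Step 4
Reactants: 6 methyl (1S)-1,3-dimethyl-2-oxocyclohexane-1-carboxylate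
Product: 7 methyl (1S)-1,3-dimethyl-2-{[(trifluoromethyl)sulfonyl]oxy}cyclohex-2-ene-1-carboxylate
Conditions: KN(SiMe3)2, THF, −78 to 0 °C; PhNTf2; aq. NH4Cl work-up
Reagents that add atoms: N-phenylbis(trifluoromethanesulfonimide), O=S(=O)(N(c1ccccc1)S(=O)(=O)C(F)(F)F)C(F)(F)F
Why: Enolate O-sulfonylation (enol triflate formation) is regiospecific because the other α-carbon is quaternary, which fixes the double bond between future C5 and C10.

Step 5
Reactants: 7 methyl (1S)-1,3-dimethyl-2-{[(trifluoromethyl)sulfonyl]oxy}cyclohex-2-ene-1-carboxylate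
Product: 8 methyl (1S)-1,3-dimethylcyclohex-2-ene-1-carboxylate
Conditions: Pd(OAc)2 (5 mol%), PPh3, Bu3N, HCO2H, DMF, 60 °C
Reagents that add atoms: none
Why: Palladium-catalysed formate reduction of the enol triflate (oxidative addition, hydride transfer from formate, reductive elimination) replaces the triflate by hydrogen and leaves the allylic quaternary centre untouched.

Step 6
Reactants: 8 methyl (1S)-1,3-dimethylcyclohex-2-ene-1-carboxylate; 9 3-(benzyloxy)cyclobutan-1-one
Product: 11 methyl (1S,4aR,8aS)-1,4a-dimethyl-6-oxo-1,2,3,4,4a,5,6,8a-octahydronaphthalene-1-carboxylate, via β-benzyloxy ketone 10 (not isolated)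
Conditions: EtAlCl2 (2.5 equiv), CH2Cl2, −78 to −40 °C, slow addition of 9 (2 equiv); 1 M aq. HCl work-up; then DBU, CH2Cl2, rt
Reagents that add atoms: none
Why: Proposed new method: EtAlCl2 should open the strained C6–C9 bond of cyclobutanone 9, which is polarised by the benzyloxy donor on C6 and the C8 carbonyl, to a 1,4-zwitterion (oxocarbenium at C6, aluminium enolate at C9) that adds across the C5=C10 alkene of 8, C5 bonding to C6 and the tertiary C10 cation then being captured by C9, so that the four-membered ring grows by two atoms into ring B with release of ring strain. The closest known reaction type is the Lewis acid-promoted formal [4+2] cycloaddition of 3-alkoxycyclobutanones with allylsilanes, silyl enol ethers and carbonyl compounds and, intramolecularly, with unactivated alkenes; new here is only the intermolecular use of an unactivated trisubstituted cycloalkene. Ring B closes stepwise, by Prins-type C5–C6 bond formation followed by a six-membered enol-endo collapse of the enolate carbon C9 on the C10 cation. C5 is controlled by the C4 stereocentre, whose pseudoaxial aluminium-complexed ester shields the β face so that C6 enters anti to it, and C10 is controlled by the tether, since the enolate can reach the cation only on the face that already carries C6, which gives the cis ring fusion with H5 and the C10 methyl on the ester face. The step needs Markovnikov regioselectivity (only C10 of the trisubstituted alkene can carry the cation), facial selectivity anti to the ester and C–C capture of the cation in preference to proton loss or lactonisation by the ester carbonyl, which low temperature and the intramolecular enolate favour. DBU finally eliminates benzyl alcohol from 10 (E1cB) to give enone 11, whose only α′-position is C9.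

Step 7
Reactants: 12 (3R)-3,7-dimethylocta-1,6-dien-3-ol [(R)-linalool]
Product: 13 tert-butyl{[(3R)-3,7-dimethylocta-1,6-dien-3-yl]oxy}dimethylsilane
Conditions: tBuMe2SiOTf, 2,6-lutidine, CH2Cl2, 0 °C
Reagents that add atoms: tert-butyldimethylsilyl trifluoromethanesulfonate, CC(C)(C)[Si](C)(C)OS(=O)(=O)C(F)(F)F
Why: Silyl triflate silylation protects the hindered tertiary allylic alcohol, and the C13 stereocentre (R, from the chiral pool) is carried through unchanged.

Step 8
Reactants: 13 tert-butyl{[(3R)-3,7-dimethylocta-1,6-dien-3-yl]oxy}dimethylsilane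
Product: 14 (4R)-4-{[tert-butyl(dimethyl)silyl]oxy}-4-methylhex-5-enal
Conditions: O3 (about 1 equiv, stopped when 13 is consumed), CH2Cl2/MeOH, −78 °C; then Me2S, −78 °C to rt
Reagents that add atoms: ozone, [O-][O+]=O
Why: Chemoselective ozonolysis with reductive work-up cleaves the electron-rich trisubstituted alkene in preference to the hindered vinyl group next to the silyloxy carbon, so the stereocentre is not touched.

Step 9
Reactants: 14 (4R)-4-{[tert-butyl(dimethyl)silyl]oxy}-4-methylhex-5-enal
Product: 15 tert-butyl(dimethyl){[(3R)-3-methyl-6-{[tri(propan-2-yl)silyl]oxy}hexa-1,5-dien-3-yl]oxy}silane (E/Z mixture)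
Conditions: iPr3SiOTf, Et3N, CH2Cl2, 0 °C to rt
Reagents that add atoms: tri(propan-2-yl)silyl trifluoromethanesulfonate, CC(C)[Si](C(C)C)(C(C)C)OS(=O)(=O)C(F)(F)F
Why: Soft enolisation and O-silylation of the aldehyde (silyl enol ether formation) moves the unsaturation onto the aldehyde carbon and its neighbour in preparation for a one-carbon degradation, the E/Z ratio being irrelevant.

Step 10
Reactants: 15 tert-butyl(dimethyl){[(3R)-3-methyl-6-{[tri(propan-2-yl)silyl]oxy}hexa-1,5-dien-3-yl]oxy}silane
Product: 17 (3R)-3-{[tert-butyl(dimethyl)silyl]oxy}-3-methylpent-4-en-1-ol, via silyloxy pentenal 16 (not isolated)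
Conditions: O3, CH2Cl2/MeOH, −78 °C; then NaBH4, −78 to 0 °C
Reagents that add atoms: ozone, [O-][O+]=O
Why: Ozonolysis of the electron-rich enol ether (much faster than that of the vinyl group) excises the terminal carbon as a silyl formate, and borohydride reduction of aldehyde 16 in the same flask gives the primary alcohol.

Step 11
Reactants: 17 (3R)-3-{[tert-butyl(dimethyl)silyl]oxy}-3-methylpent-4-en-1-ol
Product: 18 (3R)-3-{[tert-butyl(dimethyl)silyl]oxy}-3-methylpent-4-en-1-yl trifluoromethanesulfonate
Conditions: Tf2O, 2,6-lutidine, CH2Cl2, −78 °C; used at once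
Reagents that add atoms: trifluoromethanesulfonic anhydride, O=S(=O)(OS(=O)(=O)C(F)(F)F)C(F)(F)F
Why: O-Sulfonylation of the primary alcohol (triflate formation) gives an alkylating agent reactive enough for a hindered enolate, and it is used at once.

Step 12
Reactants: 11 methyl (1S,4aR,8aS)-1,4a-dimethyl-6-oxo-1,2,3,4,4a,5,6,8a-octahydronaphthalene-1-carboxylate; 18 (3R)-3-{[tert-butyl(dimethyl)silyl]oxy}-3-methylpent-4-en-1-yl trifluoromethanesulfonate
Product: 19 methyl (1S,4aS,5R,8aS)-5-[(3R)-3-{[tert-butyl(dimethyl)silyl]oxy}-3-methylpent-4-en-1-yl]-1,4a-dimethyl-6-oxo-1,2,3,4,4a,5,6,8a-octahydronaphthalene-1-carboxylate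
Conditions: LiN(iPr)2 (1.05 equiv), THF, −78 °C; then 18, DMPU, −78 to −40 °C
Reagents that add atoms: none
Why: Kinetic α′-deprotonation of the enone gives the cross-conjugated lithium dienolate at C9, and its SN2 alkylation by the primary triflate (enolate alkylation) should take place anti to the pseudoaxial C1–C10 bond, on the convex face that carries H5 and the C10 methyl, which sets C9 with the side chain cis to the C10 methyl.

Step 13
Reactants: 19 methyl (1S,4aS,5R,8aS)-5-[(3R)-3-{[tert-butyl(dimethyl)silyl]oxy}-3-methylpent-4-en-1-yl]-1,4a-dimethyl-6-oxo-1,2,3,4,4a,5,6,8a-octahydronaphthalene-1-carboxylate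
Product: 20 methyl (1S,4aS,5R,8aS)-5-[(3R)-3-{[tert-butyl(dimethyl)silyl]oxy}-3-methylpent-4-en-1-yl]-1,4a-dimethyl-6-oxodecahydronaphthalene-1-carboxylate
Conditions: [(Ph3P)CuH]6 (5 mol%), H2 (15 bar), benzene, tBuOH, rt
Reagents that add atoms: none
Why: Copper hydride-catalysed conjugate reduction under hydrogen (1,4-hydride addition, then hydrogenolysis of the copper enolate) saturates only the enone C6=C7 bond, leaves the vinyl group alone and does not touch C9 because the enolate is generated on the C7 side.

Step 14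
Reactants: 20 methyl (1S,4aS,5R,8aS)-5-[(3R)-3-{[tert-butyl(dimethyl)silyl]oxy}-3-methylpent-4-en-1-yl]-1,4a-dimethyl-6-oxodecahydronaphthalene-1-carboxylate
Product: 21 methyl (1S,4aR,5S,8aS)-5-[(3R)-3-{[tert-butyl(dimethyl)silyl]oxy}-3-methylpent-4-en-1-yl]-1,4a-dimethyl-6-methylidenedecahydronaphthalene-1-carboxylate
Conditions: Zn, CH2Br2, TiCl4, THF, 0 °C (reagent pre-formed); then 20, CH2Cl2, 0 °C to rt
Reagents that add atoms: dibromomethane, BrCBr
Why: Takai–Lombardo methylenation with the non-basic zinc/titanium methylene reagent converts the hindered, enolisable C8 ketone into the exocyclic alkene without epimerising C9 and without attacking the ester.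

Step 15
Reactants: 21 methyl (1S,4aR,5S,8aS)-5-[(3R)-3-{[tert-butyl(dimethyl)silyl]oxy}-3-methylpent-4-en-1-yl]-1,4a-dimethyl-6-methylidenedecahydronaphthalene-1-carboxylate
Product: 22 (1S,4aR,5S,8aS)-5-[(3R)-3-{[tert-butyl(dimethyl)silyl]oxy}-3-methylpent-4-en-1-yl]-1,4a-dimethyl-6-methylidenedecahydronaphthalene-1-carboxylic acid
Conditions: NaSEt, DMF, 100 °C; then 1 M aq. HCl
Reagents that add atoms: none
Why: Thiolate SN2 O-demethylation cleaves the neopentyl-type ester that resists saponification, and no stereocentre is involved.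

Step 16
Reactants: 22 (1S,4aR,5S,8aS)-5-[(3R)-3-{[tert-butyl(dimethyl)silyl]oxy}-3-methylpent-4-en-1-yl]-1,4a-dimethyl-6-methylidenedecahydronaphthalene-1-carboxylic acid
Product: 23 (1S,4aR,5S,8aS)-5-[(3R)-3-hydroxy-3-methylpent-4-en-1-yl]-1,4a-dimethyl-6-methylidenedecahydronaphthalene-1-carboxylic acid
Conditions: Bu4NF, THF, 50 °C; then aq. HCl to pH 3
Reagents that add atoms: none
Why: Fluoride-induced desilylation frees the tertiary allylic alcohol under basic conditions that cannot ionise it.

Step 17
Reactants: 23 (1S,4aR,5S,8aS)-5-[(3R)-3-hydroxy-3-methylpent-4-en-1-yl]-1,4a-dimethyl-6-methylidenedecahydronaphthalene-1-carboxylic acid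
Product: 25 (1S,4aR,5S,8aS)-5-[(3R)-3-(acetyloxy)-3-methylpent-4-en-1-yl]-1,4a-dimethyl-6-methylidenedecahydronaphthalene-1-carboxylic acid, via mixed anhydride 24 (not isolated)
Conditions: Ac2O, DMAP, Et3N, CH2Cl2, rt; then aq. NaHCO3, THF, rt; acidify to pH 4
Reagents that add atoms: acetic anhydride, CC(=O)OC(C)=O
Why: DMAP-catalysed acylation acetylates the tertiary alcohol with retention at C13, and the mixed anhydride 24 that forms at the carboxyl group is hydrolysed at its unhindered acetyl carbonyl during the bicarbonate work-up.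

**Compound list**

1 | methyl 2-oxocyclohexane-1-carboxylate | O=C1CCCCC1C(=O)OC | starting material
2 | tert-butyl D-valinate [tert-butyl (2R)-2-amino-3-methylbutanoate] | CC(C)[C@@H](N)C(=O)OC(C)(C)C | starting material
3 | methyl 2-{[(2R)-1-tert-butoxy-3-methyl-1-oxobutan-2-yl]amino}cyclohex-1-ene-1-carboxylate | COC(=O)C1=C(N[C@H](C(C)C)C(=O)OC(C)(C)C)CCCC1 | intermediate
4 | methyl (1S)-2-{[(2R)-1-tert-butoxy-3-methyl-1-oxobutan-2-yl]imino}-1-methylcyclohexane-1-carboxylate | CC(C)[C@@H](N=C1CCCC[C@]1(C)C(=O)OC)C(=O)OC(C)(C)C | intermediate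
5 | methyl (1S)-1-methyl-2-oxocyclohexane-1-carboxylate | O=C1CCCC[C@]1(C)C(=O)OC | intermediate
6 | methyl (1S)-1,3-dimethyl-2-oxocyclohexane-1-carboxylate (both C3 epimers) | O=C1C(C)CCC[C@]1(C)C(=O)OC | intermediate
7 | methyl (1S)-1,3-dimethyl-2-{[(trifluoromethyl)sulfonyl]oxy}cyclohex-2-ene-1-carboxylate | CC1=C(OS(=O)(=O)C(F)(F)F)[C@](C)(CCC1)C(=O)OC | intermediate
8 | methyl (1S)-1,3-dimethylcyclohex-2-ene-1-carboxylate | CC1=C[C@](C)(CCC1)C(=O)OC | intermediate
9 | 3-(benzyloxy)cyclobutan-1-one | O=C1CC(OCc2ccccc2)C1 | starting material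
10 | methyl (1S,4aR,8aS)-8-(benzyloxy)-1,4a-dimethyl-6-oxodecahydronaphthalene-1-carboxylate (both C8 epimers) | O=C1CC(OCc3ccccc3)[C@H]2[C@](C1)(C)CCC[C@]2(C)C(=O)OC | intermediate
11 | methyl (1S,4aR,8aS)-1,4a-dimethyl-6-oxo-1,2,3,4,4a,5,6,8a-octahydronaphthalene-1-carboxylate | O=C1C=C[C@H]2[C@](C1)(C)CCC[C@]2(C)C(=O)OC | intermediate
12 | (3R)-3,7-dimethylocta-1,6-dien-3-ol [(R)-linalool] | C=C[C@@](C)(CCC=C(C)C)O | starting material
13 | tert-butyl{[(3R)-3,7-dimethylocta-1,6-dien-3-yl]oxy}dimethylsilane | C=C[C@@](C)(CCC=C(C)C)O[Si](C)(C)C(C)(C)C | intermediate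
14 | (4R)-4-{[tert-butyl(dimethyl)silyl]oxy}-4-methylhex-5-enal | C=C[C@@](C)(CCC=O)O[Si](C)(C)C(C)(C)C | intermediate
15 | tert-butyl(dimethyl){[(3R)-3-methyl-6-{[tri(propan-2-yl)silyl]oxy}hexa-1,5-dien-3-yl]oxy}silane (E/Z mixture) | C=C[C@@](C)(CC=CO[Si](C(C)C)(C(C)C)C(C)C)O[Si](C)(C)C(C)(C)C | intermediate
16 | (3R)-3-{[tert-butyl(dimethyl)silyl]oxy}-3-methylpent-4-enal | C=C[C@@](C)(CC=O)O[Si](C)(C)C(C)(C)C | intermediate
17 | (3R)-3-{[tert-butyl(dimethyl)silyl]oxy}-3-methylpent-4-en-1-ol | C=C[C@@](C)(CCO)O[Si](C)(C)C(C)(C)C | intermediate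
18 | (3R)-3-{[tert-butyl(dimethyl)silyl]oxy}-3-methylpent-4-en-1-yl trifluoromethanesulfonate | C=C[C@@](C)(CCOS(=O)(=O)C(F)(F)F)O[Si](C)(C)C(C)(C)C | intermediate
19 | methyl (1S,4aS,5R,8aS)-5-[(3R)-3-{[tert-butyl(dimethyl)silyl]oxy}-3-methylpent-4-en-1-yl]-1,4a-dimethyl-6-oxo-1,2,3,4,4a,5,6,8a-octahydronaphthalene-1-carboxylate | C=C[C@@](C)(CC[C@H]1C(=O)C=C[C@H]2[C@]1(C)CCC[C@]2(C)C(=O)OC)O[Si](C)(C)C(C)(C)C | intermediate
20 | methyl (1S,4aS,5R,8aS)-5-[(3R)-3-{[tert-butyl(dimethyl)silyl]oxy}-3-methylpent-4-en-1-yl]-1,4a-dimethyl-6-oxodecahydronaphthalene-1-carboxylate | C=C[C@@](C)(CC[C@H]1C(=O)CC[C@H]2[C@]1(C)CCC[C@]2(C)C(=O)OC)O[Si](C)(C)C(C)(C)C | intermediate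
21 | methyl (1S,4aR,5S,8aS)-5-[(3R)-3-{[tert-butyl(dimethyl)silyl]oxy}-3-methylpent-4-en-1-yl]-1,4a-dimethyl-6-methylidenedecahydronaphthalene-1-carboxylate | C=C[C@@](C)(CC[C@H]1C(=C)CC[C@H]2[C@]1(C)CCC[C@]2(C)C(=O)OC)O[Si](C)(C)C(C)(C)C | intermediate
22 | (1S,4aR,5S,8aS)-5-[(3R)-3-{[tert-butyl(dimethyl)silyl]oxy}-3-methylpent-4-en-1-yl]-1,4a-dimethyl-6-methylidenedecahydronaphthalene-1-carboxylic acid | C=C[C@@](C)(CC[C@H]1C(=C)CC[C@H]2[C@]1(C)CCC[C@]2(C)C(=O)O)O[Si](C)(C)C(C)(C)C | intermediate
23 | (1S,4aR,5S,8aS)-5-[(3R)-3-hydroxy-3-methylpent-4-en-1-yl]-1,4a-dimethyl-6-methylidenedecahydronaphthalene-1-carboxylic acid | C=C[C@@](C)(CC[C@H]1C(=C)CC[C@H]2[C@]1(C)CCC[C@]2(C)C(=O)O)O | intermediate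
24 | acetic (1S,4aR,5S,8aS)-5-[(3R)-3-(acetyloxy)-3-methylpent-4-en-1-yl]-1,4a-dimethyl-6-methylidenedecahydronaphthalene-1-carboxylic anhydride | C=C[C@@](C)(CC[C@H]1C(=C)CC[C@H]2[C@]1(C)CCC[C@]2(C)C(=O)OC(C)=O)OC(C)=O | intermediate
25 | (1S,4aR,5S,8aS)-5-[(3R)-3-(acetyloxy)-3-methylpent-4-en-1-yl]-1,4a-dimethyl-6-methylidenedecahydronaphthalene-1-carboxylic acid | C=C[C@@](C)(CC[C@H]1C(=C)CC[C@H]2[C@]1(C)CCC[C@]2(C)C(=O)O)OC(C)=O | target

**Step count and risks**

Total step count: 17. Longest linear sequence: 12 steps (steps 1–6, then 12–17); the side-chain branch (steps 7–11) joins at step 12.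

Steps most likely to fail:

1. Step 6 (proposed new method). The intermolecular capture of the zwitterion by the hindered alkene may be too slow, so that the zwitterion condenses with itself. The C10 cation may also lose a proton or be trapped by the ester carbonyl (lactonisation), and facial selectivity with respect to C4 may be poor. The fallback uses known chemistry and builds ring B from the same four-membered-ring logic by two one-carbon expansions. It sets out from 8: dichloroketene (Cl3CCOCl, Zn(Cu), Et2O) adds to the C5=C10 alkene in a [2+2] cycloaddition to give the cis-fused methyl 7,7-dichloro-2,6-dimethyl-8-oxobicyclo[4.2.0]octane-2-carboxylate F1 (carbonyl on C5, CCl2 on C10). CH2N2 ring expansion with migration of the non-chlorinated carbon gives methyl 1,1-dichloro-4,7a-dimethyl-2-oxooctahydro-1H-indene-4-carboxylate F2. A second CH2N2 homologation of the same kind gives methyl 5,5-dichloro-1,4a-dimethyl-6-oxodecahydronaphthalene-1-carboxylate F3. Zn in AcOH removes both chlorines to give methyl (1S,4aR,8aS)-1,4a-dimethyl-6-oxodecahydronaphthalene-1-carboxylate F4, and dehydrogenation with 2-iodoxybenzoic acid (DMSO, 70 °C), possible only towards C6–C7 because C10 is quaternary, comes back to the route at 11.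

2. Step 12. Alkylation of the hindered dienolate may be slow enough for proton exchange, and attack may occur on the face syn to the C1–C10 bond, which would put the chain trans to the C10 methyl. The fallback sets C9 by C–H instead of C–C bond formation. It sets out from 11 and 18: the alkylation is run to completion without regard to selectivity to give the C9 epimer, methyl (1S,4aS,5S,8aS)-5-[(3R)-3-{[tert-butyl(dimethyl)silyl]oxy}-3-methylpent-4-en-1-yl]-1,4a-dimethyl-6-oxo-1,2,3,4,4a,5,6,8a-octahydronaphthalene-1-carboxylate F5. F5 is deprotonated again at C9 (LiN(iPr)2, THF, −78 °C; the enone offers no other kinetic site) and the dienolate is protonated at −78 °C with 2,6-di-tert-butylphenol. The proton enters on the face the electrophile preferred, which inverts C9 and comes back to the route at 19.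

3. Step 14. Methylenation of the hindered ketone may stall, the Lewis-acidic titanium reagent may strip the tertiary silyl ether, or C9 may epimerise during a long reaction. The fallback is a two-stage Peterson olefination that sets out from 20: Me3SiCH2Li with CeCl3 (THF, −78 °C) adds to the C8 ketone without enolisation to give the β-hydroxysilane methyl 5-[(3R)-3-{[tert-butyl(dimethyl)silyl]oxy}-3-methylpent-4-en-1-yl]-6-hydroxy-1,4a-dimethyl-6-[(trimethylsilyl)methyl]decahydronaphthalene-1-carboxylate F6. KH (THF, 0 °C) then eliminates the silanolate and comes back to the route at 21.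

**Further compounds**

F1 | step 6 | methyl 7,7-dichloro-2,6-dimethyl-8-oxobicyclo[4.2.0]octane-2-carboxylate (cis-fused, stereocentres as in 11) | O=C1[C@H]2[C@](C1(Cl)Cl)(C)CCC[C@]2(C)C(=O)OC
F2 | step 6 | methyl 1,1-dichloro-4,7a-dimethyl-2-oxooctahydro-1H-indene-4-carboxylate (cis-fused, stereocentres as in 11) | O=C1C[C@H]2[C@](C1(Cl)Cl)(C)CCC[C@]2(C)C(=O)OC
F3 | step 6 | methyl 5,5-dichloro-1,4a-dimethyl-6-oxodecahydronaphthalene-1-carboxylate (cis-fused, stereocentres as in 11) | O=C1CC[C@H]2[C@](C1(Cl)Cl)(C)CCC[C@]2(C)C(=O)OC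
F4 | step 6 | methyl (1S,4aR,8aS)-1,4a-dimethyl-6-oxodecahydronaphthalene-1-carboxylate | O=C1CC[C@H]2[C@](C1)(C)CCC[C@]2(C)C(=O)OC
F5 | step 12 | methyl (1S,4aS,5S,8aS)-5-[(3R)-3-{[tert-butyl(dimethyl)silyl]oxy}-3-methylpent-4-en-1-yl]-1,4a-dimethyl-6-oxo-1,2,3,4,4a,5,6,8a-octahydronaphthalene-1-carboxylate | C=C[C@@](C)(CC[C@@H]1C(=O)C=C[C@H]2[C@]1(C)CCC[C@]2(C)C(=O)OC)O[Si](C)(C)C(C)(C)C
F6 | step 14 | methyl 5-[(3R)-3-{[tert-butyl(dimethyl)silyl]oxy}-3-methylpent-4-en-1-yl]-6-hydroxy-1,4a-dimethyl-6-[(trimethylsilyl)methyl]decahydronaphthalene-1-carboxylate (ring stereocentres as in 20, carbinol centre as formed) | C=C[C@@](C)(CC[C@H]1C(O)(C[Si](C)(C)C)CC[C@H]2[C@]1(C)CCC[C@]2(C)C(=O)OC)O[Si](C)(C)C(C)(C)C
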